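**Retrosynthetic overview**

1. The strategy rests on ring A (C4a, C5, C6, C7, C8, C8a): a phloroglucinol whose C4a carries the C4 acyl carbon, the aromatic end of a cinnamoyl tetraketide. The C4a–C8a bond is cut retro-Claisen to a methyl 9-aryl-3,5,7-trioxonon-8-enoate.
2. The triketo ester is cut at C6–C7 into the 2,4,6-trianion of methyl 3,5-dioxohexanoate and a cinnamoyl N-methoxy-N-methylamide, the amide coming from a Heck reaction of the ring B aryl bromide.
3. Ring B is bought as 4-bromophenol; its two (R)-2-hydroxy-3-methylbut-3-enyl arms come from double Stille prenylation, Shi epoxidation (both stereocentres) and epoxide-to-allylic-alcohol isomerisation.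
4. Ring order: ring B (bought), ring A by Claisen folding, then ring C by O1–C2 oxa-Michael closure and dehydrogenation to the flavone.
5. Protection is all-silyl (aryl O-triisopropylsilyl, alkyl O-tert-butyldimethylsilyl), so that one buffered fluoride step ends the synthesis and no acid meets the ortho-phenol/allylic alcohol/isopropenyl array.

Key step: step 9

Assumption: compounds 4, 9 and 11 are taken as purchased reagents, and both carbinol carbons of the target are read as R from its SMILES.

**Route**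

Step 1
Reactants: 1 4-bromophenol
Product: 2 4-bromo-2,6-diiodophenol
Conditions: N-iodosuccinimide (2.1 equiv), p-TsOH·H2O (10 mol%), MeCN, 0 °C to rt
Reagents that add atoms: N-iodosuccinimide, O=C1CCC(=O)N1I
Why: Electrophilic aromatic substitution, in which the hydroxyl group directs iodination to its two free ortho positions because the para position is occupied by bromine.

Step 2
Reactants: 2 4-bromo-2,6-diiodophenol
Product: 3 (4-bromo-2,6-diiodophenoxy)triisopropylsilane
Conditions: TIPSOTf (1.3 equiv), 2,6-lutidine (2 equiv), CH2Cl2, 0 °C to rt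
Reagents that add atoms: triisopropylsilyl trifluoromethanesulfonate, CC(C)[Si](OS(=O)(=O)C(F)(F)F)(C(C)C)C(C)C
Why: Silyl triflate O-silylation reaches even a phenol flanked by two iodines, and the hindered aryl triisopropylsilyl ether is chosen because it should withstand amide bases, magnesium methoxide and hot pyridine yet leave with fluoride at the end.

Step 3
Reactants: 3 (4-bromo-2,6-diiodophenoxy)triisopropylsilane; 4 tributyl(3-methylbut-2-en-1-yl)stannane (2.4 equiv)
Product: 5 [4-bromo-2,6-bis(3-methylbut-2-en-1-yl)phenoxy]triisopropylsilane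
Conditions: Pd(PPh3)4 (5 mol%), LiCl, DMF, 80 °C
Reagents that add atoms: none
Why: Stille coupling, in which zerovalent palladium inserts into the two carbon–iodine bonds much faster than into the carbon–bromine bond and reductive elimination at the unsubstituted allyl terminus should give the linear prenyl arene.

Step 4
Reactants: 5 [4-bromo-2,6-bis(3-methylbut-2-en-1-yl)phenoxy]triisopropylsilane
Product: 6 [4-bromo-2,6-bis{[(2R)-3,3-dimethyloxiran-2-yl]methyl}phenoxy]triisopropylsilane
Conditions: D-fructose-derived Shi ketone (1,2:4,5-di-O-isopropylidene-β-D-erythro-2,3-hexodiulo-2,6-pyranose, 0.6 equiv), KHSO5 (as 2KHSO5·KHSO4·K2SO4), K2CO3, Bu4NHSO4, aqueous Na2B4O7 buffer (pH 10.5), MeCN/CH2(OMe)2, 0 °C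
Reagents that add atoms: potassium peroxymonosulfate, [K+].[O-]S(=O)(=O)OO
Why: Shi asymmetric epoxidation, in which the chiral dioxirane transfers oxygen to each electron-rich trisubstituted prenyl olefin through a spiro transition state and should set the (R) configuration at both ring CH carbons (the facial sense that gives R,R epoxides from trans olefins), the two remote olefins reacting independently so that a rare wrong-face event ends in a separable R,S diastereomer.

Step 5
Reactants: 6 [4-bromo-2,6-bis{[(2R)-3,3-dimethyloxiran-2-yl]methyl}phenoxy]triisopropylsilane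
Product: 7 (2R,2'R)-1,1'-[5-bromo-2-(triisopropylsilyloxy)-1,3-phenylene]bis(3-methylbut-3-en-2-ol)
Conditions: diethylaluminium 2,2,6,6-tetramethylpiperidide (6 equiv; from 2,2,6,6-tetramethylpiperidine, n-BuLi, then Et2AlCl), toluene, 0 °C to rt; aqueous KNaC4H4O6 work-up
Reagents that add atoms: none
Why: Epoxide-to-allylic-alcohol isomerisation with an aluminium amide, in which aluminium activates the epoxide oxygen, the C–O bond at the tertiary carbon breaks and the amide removes a proton from the methyl group cis to the ring hydrogen in a cyclic syn elimination, so the secondary carbinol carbon keeps its C–O bond and its (R) configuration.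

Step 6
Reactants: 7 (2R,2'R)-1,1'-[5-bromo-2-(triisopropylsilyloxy)-1,3-phenylene]bis(3-methylbut-3-en-2-ol)
Product: 8 {4-bromo-2,6-bis[(2R)-2-(tert-butyldimethylsilyloxy)-3-methylbut-3-en-1-yl]phenoxy}triisopropylsilane
Conditions: TBSOTf (3 equiv), 2,6-lutidine (5 equiv), CH2Cl2, −78 to 0 °C
Reagents that add atoms: tert-butyldimethylsilyl trifluoromethanesulfonate, CC(C)(C)[Si](C)(C)OS(=O)(=O)C(F)(F)F
Why: Silyl triflate silylation of the two hindered secondary allylic alcohols gives ethers that should survive the Heck conditions, the amide base, magnesium methoxide and iodine in pyridine and that leave with fluoride in the last step.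

Step 7
Reactants: 8 {4-bromo-2,6-bis[(2R)-2-(tert-butyldimethylsilyloxy)-3-methylbut-3-en-1-yl]phenoxy}triisopropylsilane; 9 N-methoxy-N-methylacrylamide (2 equiv)
Product: 10 (E)-3-{3,5-bis[(2R)-2-(tert-butyldimethylsilyloxy)-3-methylbut-3-en-1-yl]-4-(triisopropylsilyloxy)phenyl}-N-methoxy-N-methylprop-2-enamide
Conditions: Pd(OAc)2 (5 mol%), P(o-tol)3 (12 mol%), Et3N, DMF, 100 °C
Reagents that add atoms: none
Why: Mizoroki–Heck reaction, in which the unhindered aryl bromide adds to palladium, the arylpalladium species inserts the electron-poor monosubstituted acrylamide in preference to the hindered 1,1-disubstituted isopropenyl groups, and syn β-hydride elimination gives the E cinnamamide.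

Step 8
Reactants: 10 (E)-3-{3,5-bis[(2R)-2-(tert-butyldimethylsilyloxy)-3-methylbut-3-en-1-yl]-4-(triisopropylsilyloxy)phenyl}-N-methoxy-N-methylprop-2-enamide; 11 methyl 3,5-dioxohexanoate (2 equiv)
Product: 13 methyl (E)-9-{3,5-bis[(2R)-2-(tert-butyldimethylsilyloxy)-3-methylbut-3-en-1-yl]-4-(triisopropylsilyloxy)phenyl}-3,5,7-trioxonon-8-enoate, via trilithium 2,4,6-trienolate 12 (not isolated)
Conditions: 11, LiN(iPr)2 (6.2 equiv), THF, −78 to 0 °C; then 10, −78 to −20 °C; AcOH quench at −78 °C
Reagents that add atoms: none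
Why: Acylation of a β,δ-diketo ester trianion at its most basic terminal carbon by an N-methoxy-N-methylamide (Weinreb ketone synthesis), in which the chelated tetrahedral lithium adduct survives until the quench so that the new ketone is never exposed to the polyanion, and the hard terminal carbanion should add to the carbonyl carbon and not to the β-carbon of the cinnamoyl unit.

Step 9
Reactants: 13 methyl (E)-9-{3,5-bis[(2R)-2-(tert-butyldimethylsilyloxy)-3-methylbut-3-en-1-yl]-4-(triisopropylsilyloxy)phenyl}-3,5,7-trioxonon-8-enoate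
Product: 14 (E)-3-{3,5-bis[(2R)-2-(tert-butyldimethylsilyloxy)-3-methylbut-3-en-1-yl]-4-(triisopropylsilyloxy)phenyl}-1-(2,4,6-trihydroxyphenyl)prop-2-en-1-one
Conditions: Mg(OMe)2 (6 equiv, solution in MeOH), MeOH, 25 to 45 °C; AcOH then pH 5 buffer at 0 °C
Reagents that add atoms: none
Why: Magnesium methoxide converts the triketo ester into a chelated magnesium polyenolate in which C6, the carbon between the C5 and C7 carbonyls, adds to the ester carbon C1; loss of methoxide gives a 2-acylcyclohexane-1,3,5-trione that is the keto tautomer of the phloroglucinol and aromatises at once, so the C4a–C8a bond of ring A is made and chain carbon C7 becomes the C4 acyl carbon. The closest known reaction type is the biomimetic intramolecular Claisen (Dieckmann-type) cyclisation of 3,5,7-triketo esters to acylphloroglucinols, the laboratory counterpart of the chalcone synthase fold. Ring A closes in a 6-exo-trig mode, the attacked ester C=O lying outside the new ring, and aromatisation makes the closure irreversible. No stereocentre is created and the two silyloxy stereocentres of the side chains are remote from every enolisable position. What has to be controlled is the direction of folding, since attack of C6 on C1 must win over attack of C2 on the C7 ketone (aldol folding to a styryl resorcylate) and over lactonisation to a 4-hydroxy-2-pyranone; chelation of the 1,3-dicarbonyl units to magnesium in methanol lowers the electrophilicity of the ketones and leaves the ester as the acceptor, whereas aqueous hydroxide is avoided because it promotes the aldol mode. Because C8 and C9 are olefinic the chain cannot enolise beyond C7, which fixes the styryl ketone as the acyl group on C4a, and any oxa-Michael adduct of an enol oxygen onto C9 forms reversibly and drains into the aromatic product.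

Step 10
Reactants: 14 (E)-3-{3,5-bis[(2R)-2-(tert-butyldimethylsilyloxy)-3-methylbut-3-en-1-yl]-4-(triisopropylsilyloxy)phenyl}-1-(2,4,6-trihydroxyphenyl)prop-2-en-1-one
Product: 16 2-{3,5-bis[(2R)-2-(tert-butyldimethylsilyloxy)-3-methylbut-3-en-1-yl]-4-(triisopropylsilyloxy)phenyl}-5,7-dihydroxy-4H-chromen-4-one, via flavanone 15 (not isolated)
Conditions: pyridine, 90 °C; then I2 (1.1 equiv), pyridine, 90 °C
Reagents that add atoms: none
Why: Base-promoted 6-endo-trig oxa-Michael closure of the 2'-hydroxychalcone forms the O1–C2 bond of ring C, and iodine in pyridine then dehydrogenates the flavanone by α-iodination at C3 and loss of HI, a known flavanone-to-flavone oxidation run under non-acidic conditions so that the silyl ethers and isopropenyl groups should persist while the transient C2 stereocentre is erased.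

Step 11
Reactants: 16 2-{3,5-bis[(2R)-2-(tert-butyldimethylsilyloxy)-3-methylbut-3-en-1-yl]-4-(triisopropylsilyloxy)phenyl}-5,7-dihydroxy-4H-chromen-4-one
Product: 17 5,7-dihydroxy-2-{4-hydroxy-3,5-bis[(2R)-2-hydroxy-3-methylbut-3-en-1-yl]phenyl}-4H-chromen-4-one
Conditions: Bu4NF (6 equiv), AcOH (6 equiv), THF, 0 to 40 °C
Reagents that add atoms: none
Why: Fluoride-induced desilylation removes the aryl triisopropylsilyl ether and both secondary tert-butyldimethylsilyl ethers in one buffered, non-acidic operation that should leave the allylic alcohols, the isopropenyl groups and both stereocentres untouched.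

**Compound list**

1 | 4-bromophenol | Oc1ccc(Br)cc1 | starting material
2 | 4-bromo-2,6-diiodophenol | Oc1c(I)cc(Br)cc1I | intermediate
3 | (4-bromo-2,6-diiodophenoxy)triisopropylsilane | CC(C)[Si](Oc1c(I)cc(Br)cc1I)(C(C)C)C(C)C | intermediate
4 | tributyl(3-methylbut-2-en-1-yl)stannane | CCCC[Sn](CCCC)(CCCC)CC=C(C)C | starting material
5 | [4-bromo-2,6-bis(3-methylbut-2-en-1-yl)phenoxy]triisopropylsilane | CC(C)=CCc1cc(Br)cc(CC=C(C)C)c1O[Si](C(C)C)(C(C)C)C(C)C | intermediate
6 | [4-bromo-2,6-bis{[(2R)-3,3-dimethyloxiran-2-yl]methyl}phenoxy]triisopropylsilane | CC1(C)O[C@@H]1Cc1cc(Br)cc(C[C@H]2OC2(C)C)c1O[Si](C(C)C)(C(C)C)C(C)C | intermediate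
7 | (2R,2'R)-1,1'-[5-bromo-2-(triisopropylsilyloxy)-1,3-phenylene]bis(3-methylbut-3-en-2-ol) | C=C(C)[C@H](O)Cc1cc(Br)cc(C[C@@H](O)C(=C)C)c1O[Si](C(C)C)(C(C)C)C(C)C | intermediate
8 | {4-bromo-2,6-bis[(2R)-2-(tert-butyldimethylsilyloxy)-3-methylbut-3-en-1-yl]phenoxy}triisopropylsilane | C=C(C)[C@H](O[Si](C)(C)C(C)(C)C)Cc1cc(Br)cc(C[C@@H](O[Si](C)(C)C(C)(C)C)C(=C)C)c1O[Si](C(C)C)(C(C)C)C(C)C | intermediate
9 | N-methoxy-N-methylacrylamide | C=CC(=O)N(C)OC | starting material
10 | (E)-3-{3,5-bis[(2R)-2-(tert-butyldimethylsilyloxy)-3-methylbut-3-en-1-yl]-4-(triisopropylsilyloxy)phenyl}-N-methoxy-N-methylprop-2-enamide | C=C(C)[C@H](O[Si](C)(C)C(C)(C)C)Cc1cc(/C=C/C(=O)N(C)OC)cc(C[C@@H](O[Si](C)(C)C(C)(C)C)C(=C)C)c1O[Si](C(C)C)(C(C)C)C(C)C | intermediate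
11 | methyl 3,5-dioxohexanoate | CC(=O)CC(=O)CC(=O)OC | starting material
12 | trilithium 2,4,6-trienolate of methyl 3,5-dioxohexanoate | [Li+].[Li+].[Li+].C=C([O-])C=C([O-])C=C([O-])OC | intermediate (not isolated)
13 | methyl (E)-9-{3,5-bis[(2R)-2-(tert-butyldimethylsilyloxy)-3-methylbut-3-en-1-yl]-4-(triisopropylsilyloxy)phenyl}-3,5,7-trioxonon-8-enoate | C=C(C)[C@H](O[Si](C)(C)C(C)(C)C)Cc1cc(/C=C/C(=O)CC(=O)CC(=O)CC(=O)OC)cc(C[C@@H](O[Si](C)(C)C(C)(C)C)C(=C)C)c1O[Si](C(C)C)(C(C)C)C(C)C | intermediate (key-step precursor)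
14 | (E)-3-{3,5-bis[(2R)-2-(tert-butyldimethylsilyloxy)-3-methylbut-3-en-1-yl]-4-(triisopropylsilyloxy)phenyl}-1-(2,4,6-trihydroxyphenyl)prop-2-en-1-one | C=C(C)[C@H](O[Si](C)(C)C(C)(C)C)Cc1cc(/C=C/C(=O)c2c(O)cc(O)cc2O)cc(C[C@@H](O[Si](C)(C)C(C)(C)C)C(=C)C)c1O[Si](C(C)C)(C(C)C)C(C)C | intermediate (key-step product)
15 | 2-{3,5-bis[(2R)-2-(tert-butyldimethylsilyloxy)-3-methylbut-3-en-1-yl]-4-(triisopropylsilyloxy)phenyl}-5,7-dihydroxychroman-4-one (both C2 epimers) | C=C(C)[C@H](O[Si](C)(C)C(C)(C)C)Cc1cc(C2CC(=O)c3c(O)cc(O)cc3O2)cc(C[C@@H](O[Si](C)(C)C(C)(C)C)C(=C)C)c1O[Si](C(C)C)(C(C)C)C(C)C | intermediate (not isolated)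
16 | 2-{3,5-bis[(2R)-2-(tert-butyldimethylsilyloxy)-3-methylbut-3-en-1-yl]-4-(triisopropylsilyloxy)phenyl}-5,7-dihydroxy-4H-chromen-4-one | C=C(C)[C@H](O[Si](C)(C)C(C)(C)C)Cc1cc(-c2cc(=O)c3c(O)cc(O)cc3o2)cc(C[C@@H](O[Si](C)(C)C(C)(C)C)C(=C)C)c1O[Si](C(C)C)(C(C)C)C(C)C | intermediate
17 | 5,7-dihydroxy-2-{4-hydroxy-3,5-bis[(2R)-2-hydroxy-3-methylbut-3-en-1-yl]phenyl}-4H-chromen-4-one | C=C(C)[C@H](O)Cc1cc(-c2cc(=O)c3c(O)cc(O)cc3o2)cc(C[C@@H](O)C(=C)C)c1O | target

**Step count**

Total steps: 11. Longest linear sequence: 11 steps (1 to 17).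

**Steps most likely to fail**

Step 9 (Claisen folding). The chain may fold the aldol way (C2 onto C7) to a styryl resorcylate, lactonise to a 4-hydroxy-2-pyranone, or lose the ester by methanolysis without C–C bond formation. The fallback builds ring A from a preformed phloroglucinol ketone; it sets out from aryl bromide 8 and comes back at chalcone 14.
- Bromine–lithium exchange on 8 (n-BuLi, THF, −78 °C) and formylation with DMF should give 3,5-bis[(2R)-2-(tert-butyldimethylsilyloxy)-3-methylbut-3-en-1-yl]-4-(triisopropylsilyloxy)benzaldehyde F1.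
- Commercial 2',4',6'-trihydroxyacetophenone is silylated (TBSOTf, Et3N, CH2Cl2) to 1-[2,4,6-tris(tert-butyldimethylsilyloxy)phenyl]ethan-1-one F2.
- The lithium enolate of F2 (LiN(SiMe3)2, THF, −78 °C) adds to F1 to give the β-hydroxy ketone aldol adduct F3.
- Mesylation and elimination (MsCl, excess Et3N, CH2Cl2, 0 °C to rt) gives the ring A tris(tert-butyldimethylsilyl) chalcone F4.
- Brief K2CO3 in MeOH at 0 °C removes the three activated aryl silyl ethers of ring A, while the alkyl silyl ethers and the hindered aryl triisopropylsilyl ether should stay, which returns 14.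

Step 8 (trianion acylation). The trianion may add to the β-carbon of the cinnamoyl unit, may be quenched by proton transfer before acylation, or the triketo ester may cyclise during work-up. The fallback assembles the chain in two stages; it sets out from amide 10 and comes back at triketo ester 13.
- Dilithio pentane-2,4-dione (pentane-2,4-dione, LiN(iPr)2 2.1 equiv, THF, 0 °C) is acylated by 10 to give (E)-8-{3,5-bis[(2R)-2-(tert-butyldimethylsilyloxy)-3-methylbut-3-en-1-yl]-4-(triisopropylsilyloxy)phenyl}oct-7-ene-2,4,6-trione F5.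
- The trianion of F5 (LiN(iPr)2 3.2 equiv, THF) is carboxylated at the terminal methyl carbon with CO2 to give (E)-9-{3,5-bis[(2R)-2-(tert-butyldimethylsilyloxy)-3-methylbut-3-en-1-yl]-4-(triisopropylsilyloxy)phenyl}-3,5,7-trioxonon-8-enoic acid F6.
- F6 is esterified at once with Me3SiCHN2 in MeOH/toluene at 0 °C to give 13.

Step 10 (flavone formation). Iodine may substitute ring A at C6 or C8, add across the isopropenyl groups, or the dehydrogenation may stall at the flavanone. The fallback masks the phenols and oxidises a silyl enol ether at low temperature; it sets out from chalcone 14 and comes back at flavone 16.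
- 14 is closed to flavanone 15, now isolated (NaOAc, EtOH, reflux).
- TMSOTf and Et3N (CH2Cl2, 0 °C) convert 15 into 2-{3,5-bis[(2R)-2-(tert-butyldimethylsilyloxy)-3-methylbut-3-en-1-yl]-4-(triisopropylsilyloxy)phenyl}-4,5,7-tris(trimethylsilyloxy)-2H-chromene F7.
- DDQ (1.1 equiv, 2,4,6-collidine, CH2Cl2, 0 °C to rt) oxidises the silyl enol ether to the enone, and brief MeOH with catalytic K2CO3 at 0 °C frees the two aryl trimethylsilyl ethers to give 16.

**Further compounds**

F1 | step 9 | 3,5-bis[(2R)-2-(tert-butyldimethylsilyloxy)-3-methylbut-3-en-1-yl]-4-(triisopropylsilyloxy)benzaldehyde | C=C(C)[C@H](O[Si](C)(C)C(C)(C)C)Cc1cc(C=O)cc(C[C@@H](O[Si](C)(C)C(C)(C)C)C(=C)C)c1O[Si](C(C)C)(C(C)C)C(C)C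
F2 | step 9 | 1-[2,4,6-tris(tert-butyldimethylsilyloxy)phenyl]ethan-1-one | CC(=O)c1c(O[Si](C)(C)C(C)(C)C)cc(O[Si](C)(C)C(C)(C)C)cc1O[Si](C)(C)C(C)(C)C
F3 | step 9 | 3-{3,5-bis[(2R)-2-(tert-butyldimethylsilyloxy)-3-methylbut-3-en-1-yl]-4-(triisopropylsilyloxy)phenyl}-3-hydroxy-1-[2,4,6-tris(tert-butyldimethylsilyloxy)phenyl]propan-1-one (both carbinol epimers) | C=C(C)[C@H](O[Si](C)(C)C(C)(C)C)Cc1cc(C(O)CC(=O)c2c(O[Si](C)(C)C(C)(C)C)cc(O[Si](C)(C)C(C)(C)C)cc2O[Si](C)(C)C(C)(C)C)cc(C[C@@H](O[Si](C)(C)C(C)(C)C)C(=C)C)c1O[Si](C(C)C)(C(C)C)C(C)C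
F4 | step 9 | (E)-3-{3,5-bis[(2R)-2-(tert-butyldimethylsilyloxy)-3-methylbut-3-en-1-yl]-4-(triisopropylsilyloxy)phenyl}-1-[2,4,6-tris(tert-butyldimethylsilyloxy)phenyl]prop-2-en-1-one | C=C(C)[C@H](O[Si](C)(C)C(C)(C)C)Cc1cc(/C=C/C(=O)c2c(O[Si](C)(C)C(C)(C)C)cc(O[Si](C)(C)C(C)(C)C)cc2O[Si](C)(C)C(C)(C)C)cc(C[C@@H](O[Si](C)(C)C(C)(C)C)C(=C)C)c1O[Si](C(C)C)(C(C)C)C(C)C
F5 | step 8 | (E)-8-{3,5-bis[(2R)-2-(tert-butyldimethylsilyloxy)-3-methylbut-3-en-1-yl]-4-(triisopropylsilyloxy)phenyl}oct-7-ene-2,4,6-trione | C=C(C)[C@H](O[Si](C)(C)C(C)(C)C)Cc1cc(/C=C/C(=O)CC(=O)CC(C)=O)cc(C[C@@H](O[Si](C)(C)C(C)(C)C)C(=C)C)c1O[Si](C(C)C)(C(C)C)C(C)C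
F6 | step 8 | (E)-9-{3,5-bis[(2R)-2-(tert-butyldimethylsilyloxy)-3-methylbut-3-en-1-yl]-4-(triisopropylsilyloxy)phenyl}-3,5,7-trioxonon-8-enoic acid | C=C(C)[C@H](O[Si](C)(C)C(C)(C)C)Cc1cc(/C=C/C(=O)CC(=O)CC(=O)CC(=O)O)cc(C[C@@H](O[Si](C)(C)C(C)(C)C)C(=C)C)c1O[Si](C(C)C)(C(C)C)C(C)C
F7 | step 10 | 2-{3,5-bis[(2R)-2-(tert-butyldimethylsilyloxy)-3-methylbut-3-en-1-yl]-4-(triisopropylsilyloxy)phenyl}-4,5,7-tris(trimethylsilyloxy)-2H-chromene | C=C(C)[C@H](O[Si](C)(C)C(C)(C)C)Cc1cc(C2C=C(O[Si](C)(C)C)c3c(O[Si](C)(C)C)cc(O[Si](C)(C)C)cc3O2)cc(C[C@@H](O[Si](C)(C)C(C)(C)C)C(=C)C)c1O[Si](C(C)C)(C(C)C)C(C)C
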